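The numbers are those of an exercise, and the outcome is calculated.

A leftover of X is lost Q, and so is a surplus of Z, so the charge of D we want lies between those two faults.

| flask | X | D | time |
|---|---|---|---|
| summer | 2.0 mM | 1.20 equiv | 40 s |
| autumn | 2.0 mM | 2.50 equiv | 40 s |
| spring | 2.0 mM | 5.00 equiv | 40 s |

    X + Z → Q (k1 = 291 /M/s)
    Z + Q → G (k2 = 10.5 /M/s)
    D ⇌ Z, rate k3*(cs3 - [Z]) while solid is left; crystals form when [Z] > cs3 (cs3 = 1.5 mM, k3 = 2.59 /s)
    2 Z → J (k4 = 15.1 /M/s)
    Z → E (k5 = 0.253 /s)

- where a step has two of a species, its rate is k times that concentration squared, and two are used at each turn
- solid, in amounts per volume of the solution: D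
- at the start none of D is in solution
- "hardly changes" means that all values lie within two and a half points (for a concentration: within two and a half percent of the largest)
- run time (summer): 40 s

* amount of Q at the end, in percent of the X charged for summer, autumn, spring, in this order
* how that number moves from the first to the last of them (hardly changes / falls, then rises / rises, then falls / rises all the way / falls all the way)

What can be said without integrating anything? X and Q are each taken, and E is made, in proportion to Z, so the amount of E formed works as a clock for X and Q, however unevenly the solid feeds Z. Set a = 1.15 /mM and b = 0.0415 /mM. At E on this clock, the fraction of X left is exp(−aE), and the fraction standing as Q is a/(a−b) × (exp(−bE) − exp(−aE)).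

Where does Q peak? Setting the slope to nothing gives ln(a/b)/(a−b), which is 3.00 mM of E, the peak mark. There Q is 88.3% and X is 3.19%.

What does the mark cost in Z? It costs the E, the X used, and a second Z for each G: 5.10 mM, or 2.55 equivalents.

You left out J. Yes. With Z at its solubility, J takes 17.9% as much Z as E does, and with that full share on the E of the mark my estimate of the best charge moves up to 2.82 equivalents.

Does the run last? The half-life of Z by the step to E is 2.74 s, far shorter than the run. With Z near solubility, that step drains 0.380 mM/s, faster than the 0.250 mM/s that would empty spring's charge in the run.

And the flasks? In summer D is the limiting reagent. Leaving a third of X costs 2.29 mM of Z against 2.40 mM charged, so I commit to Q near 66.7%, less what G takes. Autumn's charge stands just below the best one, so its Q lies close under 88.3%. Spring pays for X, and for a second Z on a G that I guess at 20.0% of the X charged, leaving 7.60 mM for E, or 6.45 mM with J at its full share. That puts Q between 75.7% and 79.4%.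

The forecast gives 65%, 88% and 79%, a row that rises, then falls, with its summer value lower than my figure, and says of spring that “this extra Z exposure slowly turns more Q into G”.

The flask gives 65.0%, 88.0% and 78.7%, so the row rises, then falls. The row turns at 2.7 equiv, with 88.3% of Q there. Autumn ended with 2.64 mM of E, short of the mark of 3.00 mM, and spring with 6.64 mM, past it. On the clock, autumn's E gives 88.0% of Q. Spring's E gives 78.8%, with G at 21.2%.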